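**Plan**
- Retrosynthesis: the two O–CH3 bonds of a dimethyl ether are cut first, then the pyranone ring is opened in one operation at C4a–C4, C4–C3 and O1–C2.
- Enabling feature: in the γ-pyranone ring, C4 is a lone carbonyl carbon bridging arene carbon C4a and the C2=C3 unit, and O1 sits ortho to C4a. C4 can therefore be carbon monoxide, C2–C3 a terminal alkyne carrying the C21 chain, and C4a/O1 an ortho-iodophenol.
- Forward: 3,5-dimethoxyphenol is iodinated ortho to the hydroxyl; 1-docosanol (C22) is oxidised and homologated by one carbon to 1-tricosyne.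
- Palladium then joins iodophenol, CO and alkyne to an ortho-hydroxyaryl ynone, which a secondary amine relays into the chromone, the only ring formed; boron tribromide finally frees the 5,7-diol.
- Stereochemistry: the target has no stereocentre and no stereogenic double bond, so nothing has to be set or preserved.

Key step: step 4

Remark: the target is achiral, so the requirement of a single enantiomer is met by the constitution alone; the side chain is read as unbranched henicosyl (C21).

**Route**

Step 1
Reactants: 1 3,5-dimethoxyphenol
Product: 2 2-iodo-3,5-dimethoxyphenol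
Conditions: NIS (1.0 equiv), CH2Cl2, −20 → 0 °C, dark
Reagents that add atoms: N-iodosuccinimide, O=C1CCC(=O)N1I
Why: Electrophilic aromatic iodination, in which the hydroxyl-directed positions C2/C6 (each also para to one methoxy group) should be attacked in preference to C4, which is flanked by two methoxy groups, while one equivalent of reagent at low temperature limits di-iodination.

Step 2
Reactants: 3 1-docosanol
Product: 4 docosanal
Conditions: TEMPO (10 mol%), PhI(OAc)2 (1.1 equiv), CH2Cl2, 25–35 °C
Reagents that add atoms: none
Why: Oxoammonium-mediated (TEMPO/PhI(OAc)2) oxidation of a primary alcohol should stop cleanly at the aldehyde in anhydrous dichloromethane, and the saturated chain offers no competing site.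

Step 3
Reactants: 4 docosanal
Product: 5 1-tricosyne
Conditions: dimethyl (1-diazo-2-oxopropyl)phosphonate (1.3 equiv), K2CO3 (2 equiv), MeOH/THF (1:1), 0 °C → rt
Reagents that add atoms: dimethyl (1-diazo-2-oxopropyl)phosphonate, CC(=O)C(=[N+]=[N-])P(=O)(OC)OC
Why: Seyferth–Gilbert homologation in the Ohira–Bestmann variant, in which methanolysis releases the diazomethylphosphonate anion, Horner–Wadsworth–Emmons-type olefination gives a diazoalkene, and loss of N2 with 1,2-hydride shift delivers the terminal alkyne under carbonate conditions mild enough for an enolisable aldehyde.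

Step 4
Reactants: 2 2-iodo-3,5-dimethoxyphenol; 5 1-tricosyne; 6 carbon monoxide
Product: 9 2-henicosyl-5,7-dimethoxy-4H-chromen-4-one, via 2-hydroxyaryl ynone 7 (not isolated), via diethylamino enone 8 (not isolated)
Conditions: PdCl2(dppf) (5 mol%), CO (20 bar), Et2NH/toluene (1:1), 110 °C, autoclave, no copper
Reagents that add atoms: none
Why: Pd(0) should insert into the C–I bond of 2, CO insertion gives the aroyl–palladium species, and transfer of the amine-generated acetylide of 5 followed by reductive elimination gives ynone 7, forming C4a–C4 and C4–C3. Diethylamine then adds in conjugate fashion to 7 to give β-amino enone 8, and the ortho hydroxyl attacks the β-carbon and expels the amine (addition–elimination), forming O1–C2. The closest known reaction type is the carbonylative Sonogashira coupling–annulation of 2-iodophenols with terminal alkynes to chromones and flavones in a secondary amine. The pyranone ring closes in a net 6-endo-dig sense with respect to the ynone, realised as a 6-endo-trig attack on the enaminone; no stereocentre is created. Two selectivities are needed: carbonylative over direct alkynylation (which would lead on to a benzofuran), secured by CO pressure, the absence of copper and fast CO insertion into the electron-rich aryl–palladium bond; and 6-endo over 5-exo closure (aurone), secured because the amine makes the β-carbon the only site open to the phenol. The free hydroxyl is already ortho to the iodide and the methyl ethers are inert to these conditions.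

Step 5
Reactants: 9 2-henicosyl-5,7-dimethoxy-4H-chromen-4-one
Product: 10 2-henicosyl-5,7-dihydroxy-4H-chromen-4-one
Conditions: BBr3 (6 equiv), CH2Cl2, −78 °C → rt; then ice–water
Reagents that add atoms: none
Why: Lewis-acid cleavage of aryl methyl ethers, in which boron coordinates the ether oxygen and bromide attacks the methyl group; the C5 ether is assisted by chelation to the C4 carbonyl, excess reagent at room temperature should also open the C7 ether, and the alkyl chain and pyranone are not affected.

**Compound list**
1 | 3,5-dimethoxyphenol | COc1cc(O)cc(OC)c1 | starting material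
2 | 2-iodo-3,5-dimethoxyphenol | COc1cc(O)c(I)c(OC)c1 | intermediate
3 | 1-docosanol | CCCCCCCCCCCCCCCCCCCCCCO | starting material
4 | docosanal | CCCCCCCCCCCCCCCCCCCCCC=O | intermediate
5 | 1-tricosyne | C#CCCCCCCCCCCCCCCCCCCCCCC | intermediate
6 | carbon monoxide | [C-]#[O+] | starting material
7 | 1-(2-hydroxy-4,6-dimethoxyphenyl)tetracos-2-yn-1-one | CCCCCCCCCCCCCCCCCCCCCC#CC(=O)c1c(O)cc(OC)cc1OC | intermediate
8 | (2E)-3-(diethylamino)-1-(2-hydroxy-4,6-dimethoxyphenyl)tetracos-2-en-1-one (drawn as the E isomer; the geometry is lost on ring closure) | CCN(CC)/C(CCCCCCCCCCCCCCCCCCCCC)=C/C(=O)c1c(O)cc(OC)cc1OC | intermediate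
9 | 2-henicosyl-5,7-dimethoxy-4H-chromen-4-one | CCCCCCCCCCCCCCCCCCCCCc1cc(=O)c2c(OC)cc(OC)cc2o1 | intermediate
10 | 2-henicosyl-5,7-dihydroxy-4H-chromen-4-one (CNP0326895.0) | CCCCCCCCCCCCCCCCCCCCCc1cc(=O)c2c(O)cc(O)cc2o1 | target

**Totals**
Total step count: 5.
Longest linear sequence: 4 steps (3 → 4 → 5 → 9 → 10).

**Steps most likely to fail**

Step 4. The aroyl–palladium intermediate may be intercepted by diethylamine (aminocarbonylation to the amide), CO insertion may be outrun by direct alkynylation followed by closure to a benzofuran, or oxidative addition into the hindered, electron-rich C–I bond may be slow. The fallback builds the ynone without palladium or CO; it sets out from alkyne 5 and returns to the route at ynone 7, and from there at 9. Commercial 2-hydroxy-4,6-dimethoxybenzaldehyde would be protected (MOMCl, i-Pr2NEt, CH2Cl2) as 2-(methoxymethoxy)-4,6-dimethoxybenzaldehyde F1. Addition of the lithium acetylide of 5 (n-BuLi, THF, −20 °C) should give racemic 1-[2-(methoxymethoxy)-4,6-dimethoxyphenyl]tetracos-2-yn-1-ol F2. Oxidation of the propargylic alcohol (MnO2, CH2Cl2) should give 1-[2-(methoxymethoxy)-4,6-dimethoxyphenyl]tetracos-2-yn-1-one F3. Removal of the acetal (HCl, MeOH/THF) would release 7, which on warming with Et2NH in EtOH should close through 8 to 9.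

Step 1. Iodination may occur para to the hydroxyl (between the two methoxy groups), over-iodination may compete, and the electron-rich iodide may lose iodine on handling. The fallback fixes the position by directed ortho-metalation; it sets out from 1 and returns at 2. Carbamoylation of 1 (ClC(O)NEt2, NaH, THF) would give 3,5-dimethoxyphenyl N,N-diethylcarbamate F4. Lithiation next to the carbamate, the strongest director on the ring (s-BuLi, TMEDA, THF, −78 °C), and quenching with I2 should give 2-iodo-3,5-dimethoxyphenyl N,N-diethylcarbamate F5. Hydrolysis (NaOH, EtOH/H2O, reflux) would then release 2.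

Step 5. After fast, chelation-assisted loss of the C5 methyl group, cleavage of the C7 methyl ether may stall, and forcing conditions may degrade the pyranone. The fallback replaces methyl by benzyl ethers, which are removed under neutral conditions; it sets out from alkyne 5 (with CO 6) and returns at target 10. Commercial 3,5-bis(benzyloxy)phenol would be iodinated as in step 1 (NIS, CH2Cl2) to 3,5-bis(benzyloxy)-2-iodophenol F6. Under the conditions of step 4 with 5 and 6, this should pass through 1-[2,4-bis(benzyloxy)-6-hydroxyphenyl]tetracos-2-yn-1-one F7 and (2E)-1-[2,4-bis(benzyloxy)-6-hydroxyphenyl]-3-(diethylamino)tetracos-2-en-1-one F8 to 5,7-bis(benzyloxy)-2-henicosyl-4H-chromen-4-one F9. Hydrogenolysis (H2, Pd/C, EtOAc/THF, rt) should then give 10.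

**Further compounds**
F1 | step 4 | 2-(methoxymethoxy)-4,6-dimethoxybenzaldehyde | COCOc1cc(OC)cc(OC)c1C=O
F2 | step 4 | rac-1-[2-(methoxymethoxy)-4,6-dimethoxyphenyl]tetracos-2-yn-1-ol | CCCCCCCCCCCCCCCCCCCCCC#CC(O)c1c(OCOC)cc(OC)cc1OC
F3 | step 4 | 1-[2-(methoxymethoxy)-4,6-dimethoxyphenyl]tetracos-2-yn-1-one | CCCCCCCCCCCCCCCCCCCCCC#CC(=O)c1c(OCOC)cc(OC)cc1OC
F4 | step 1 | 3,5-dimethoxyphenyl N,N-diethylcarbamate | CCN(CC)C(=O)Oc1cc(OC)cc(OC)c1
F5 | step 1 | 2-iodo-3,5-dimethoxyphenyl N,N-diethylcarbamate | CCN(CC)C(=O)Oc1cc(OC)cc(OC)c1I
F6 | step 5 | 3,5-bis(benzyloxy)-2-iodophenol | Oc1cc(OCc2ccccc2)cc(OCc2ccccc2)c1I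
F7 | step 5 | 1-[2,4-bis(benzyloxy)-6-hydroxyphenyl]tetracos-2-yn-1-one | CCCCCCCCCCCCCCCCCCCCCC#CC(=O)c1c(O)cc(OCc2ccccc2)cc1OCc1ccccc1
F8 | step 5 | (2E)-1-[2,4-bis(benzyloxy)-6-hydroxyphenyl]-3-(diethylamino)tetracos-2-en-1-one | CCN(CC)/C(CCCCCCCCCCCCCCCCCCCCC)=C/C(=O)c1c(O)cc(OCc2ccccc2)cc1OCc1ccccc1
F9 | step 5 | 5,7-bis(benzyloxy)-2-henicosyl-4H-chromen-4-one | CCCCCCCCCCCCCCCCCCCCCc1cc(=O)c2c(OCc3ccccc3)cc(OCc3ccccc3)cc2o1
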